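At the last reading, 80.0 min into each run, electrophile stands at 24.9%, 25.4% and 24.7% of its charge for free base at 0.18 M, 0.20 M and 0.27 M, in no order of the base, so the three runs are pooled and the three new flasks get one number.

| setting | Monday's | Tuesday's | Friday's | dawn | winter | spring |
|---|---|---|---|---|---|---|
| electrophile | 0.15 M | 0.15 M | 0.15 M | 0.15 M | 0.15 M | 0.15 M |
| nucleophile | 0.165 M | 0.165 M | 0.165 M | 0.165 M | 0.165 M | 0.165 M |
| free base | 0.18 M | 0.20 M | 0.27 M | 0.280 M | 0.170 M | 0.210 M |
| scavenger | 0.15 M | 0.15 M | 0.15 M | 0.150 M | 0.150 M | 0.150 M |
| remark | run made earlier | run made earlier | run made earlier |  |  |  |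
| time |  |  |  | 2.5 h | 2.5 h | 2.5 h |

| run | time / min | electrophile / % | target / % |
|---|---|---|---|
| Monday's | 15.0 | 64.4 | 20.4 |
| Monday's | 30.0 | 48.0 | 20.7 |
| Monday's | 50.0 | 36.5 | 17.9 |
| Monday's | 60.0 | 32.1 | 16.7 |
| Monday's | 80.0 | 24.9 | 15.3 |
| Tuesday's | 15.0 | 64.1 | 20.8 |
| Tuesday's | 30.0 | 48.2 | 20.9 |
| Tuesday's | 50.0 | 35.5 | 18.0 |
| Tuesday's | 60.0 | 31.6 | 17.3 |
| Tuesday's | 80.0 | 25.4 | 15.4 |
| Friday's | 15.0 | 64.4 | 20.8 |
| Friday's | 30.0 | 48.0 | 21.2 |
| Friday's | 50.0 | 35.7 | 18.8 |
| Friday's | 60.0 | 31.2 | 17.9 |
| Friday's | 80.0 | 24.7 | 15.2 |

(each reading ± 0.3 percentage points)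

* part of the electrophile that has reacted at the end, dawn
* part of the electrophile that has reacted at the end, winter
* part of the electrophile that has reacted at the end, spring
* what raising the concentration of free base from its lowest to its highest value here does to the part of the electrophile that has reacted (changes below 5 percentage points count as none) (it rises / it falls / no change)



The pooled fall between the last two readings gives 0.0118 min⁻¹: this is the late pace, the fraction of the electrophile present that goes per minute. Over the 70.0 min still to run it makes a reach of 0.824, starting from a pooled 25.0%. Two extremes can be solved in the head. If electrophile's partner stood still, the pace would hold (pseudo-first-order), and the last value times the exponential of minus the reach leaves 11.0%. If the partner fell in step with electrophile, the pace would sink with it (second order), and the last value over one plus the reach leaves 13.7%. Target, the one possible partner that is read, falls at 0.00614 min⁻¹, about half the pace of electrophile, so the flask should lie between the two, and their mean serves: 87.7% reacted, give or take 1.4 percentage points, in dawn, winter and spring alike, with no change along the free base.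

The forecast, which stands lower than this reckoning in each flask  and differs from it in the trend, reads 85%, 78% and 84% for dawn, winter and spring and it rises for the trend, holding that the “lowest-base run may therefore stall”.

The flasks give 87.7%, 87.0% and 87.3% for dawn, winter and spring, so no change, with a change of 0.7 points. In winter 93.6% of the charged free base is still free at the end. The late pace once more: dawn stopped at 1.90 h has a reach of 0.397, and the mean of the two curves then lies 5 points below its figure for the full time, where the computed flask has moved by 5 points.

    electrophile + target → side product (k = 0.300 L mol⁻¹ min⁻¹)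
    acid set free + free base ⇌ idle adduct, settled at all times (K = 160 L mol⁻¹)
    acid set free + free base ⇌ salt of the base (K = 19.0 L mol⁻¹, k = 7.30 L mol⁻¹ min⁻¹)
    nucleophile + acid set free ⇌ protonated nucleophile, settled at all times (K = 5700 L mol⁻¹)
    acid set free + scavenger → scavenged by-product (k = 4.70 L mol⁻¹ min⁻¹)
    2 nucleophile → self-condensation product (k = 0.120 L mol⁻¹ min⁻¹)
    electrophile + nucleophile → acid set free + target (k = 0.250 L mol⁻¹ min⁻¹)

A neighbour of spring, charged with 0.26 M of electrophile on the same nucleophile, is reckoned the same way: a partner standing still keeps the reacted share at 87.7%, a partner allowing the same 0.131 M as reckoned for spring gives 50.6%, and their mean is 69.2%. The computed flask reaches 74.9%.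

(The data are simulated for substances that don't exist; noise was put on by code.)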